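**Plan**
- Retrosynthesis: cut the C2–C1′ bond of the heptenyl chain (Stille), then cut the two ring bonds C3–C4 and C5–C6 together, which releases C4–C5 as a cis-enediol unit.
- Enabling feature: the C4–C5 cis-glycol lies between sp2 C3 and the enolisable C6, so C3=C2–C1(O)=C6 is a 2-oxy-1,3-diene. The carbocycle is therefore the CO2-extrusion product of a 2-pyrone [4+2] adduct (pyrone C3, C4, C5, C6 = target C3, C2, C1, C6). The lactone bridge is a temporary ring, and the pyrone C3 ester is the activating group that later becomes CH2OH.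
- Forward: bromofuran 1 → furyl carbinol with the butenoate chain (allylboration, cross-metathesis) → furan-to-pyrone ring change (Achmatowicz, oxidation, O-silylation) → cycloaddition with a dioxole and loss of CO2 gives the carbocycle → ester reduction, enone unveiling, α-iodination, Stille coupling, global deprotection.
- Stereochemistry: C4/C5 are cis from the dioxole geometry and (4R,5S) from a chiral Cu–bis(oxazoline) catalyst; C6 comes from kinetic protonation anti to the acetonide; the chain carbinol comes from (R)-propylene oxide; the E-alkenes come from cross-metathesis and syn-hydrostannation.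

Key step: step 6

Ring numbering used for all carbocycles: C1 = carbonyl (or O-bearing) carbon, C2 = carbon that finally bears the heptenyl chain, C3 = carbon bearing CH2OH (ester precursor), C4 and C5 = O-bearing sp3 carbons, C6 = carbon bearing the butenoate chain.

Remark: 2,2-dimethyl-1,3-dioxole (10) is taken as a purchasable reagent, and the (S,S)-ligand is assumed to expose the pyrone face that leads to (4R,5S); the (R,R)-ligand is used instead if the sense proves opposite.

**Step 1**
Reactants: 1 4-bromofuran-2-carbaldehyde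
Product: 2 methyl 5-formylfuran-3-carboxylate
Conditions: CO (1 atm), Pd(OAc)2 (2 mol %), Xantphos (4 mol %), Et3N, MeOH, 70 °C
Reagents that add atoms: carbon monoxide [C-]#[O+]; methanol CO
Why: Palladium-catalysed alkoxycarbonylation of the heteroaryl bromide (oxidative addition, CO insertion, methanolysis) should install the ester that later chelates the Lewis acid and ends as the C3 hydroxymethyl group, the aldehyde being untouched.

**Step 2**
Reactants: 2 methyl 5-formylfuran-3-carboxylate; 3 allylboronic acid pinacol ester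
Product: 4 methyl 5-(1-hydroxybut-3-en-1-yl)furan-3-carboxylate (racemic)
Conditions: toluene, rt; then H2O
Reagents that add atoms: none
Why: Uncatalysed allylboration of the aldehyde through a six-membered chair transition state should give the homoallylic furyl carbinol, whose stereocentre is irrelevant because that carbon becomes sp2 in pyrone 9.

**Step 3**
Reactants: 4 methyl 5-(1-hydroxybut-3-en-1-yl)furan-3-carboxylate; 5 tert-butyl methacrylate
Product: 6 tert-butyl (E)-5-hydroxy-5-[4-(methoxycarbonyl)furan-2-yl]-2-methylpent-2-enoate (racemic)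
Conditions: 5 (5 equiv), second-generation Hoveyda–Grubbs catalyst (5 mol %), CH2Cl2, 40 °C
Reagents that add atoms: none
Why: Olefin cross-metathesis of the terminal alkene with the 1,1-disubstituted acrylate should give the trisubstituted enoate with the thermodynamically favoured E geometry, ethene being lost.

**Step 4**
Reactants: 6 tert-butyl (E)-5-hydroxy-5-[4-(methoxycarbonyl)furan-2-yl]-2-methylpent-2-enoate
Product: 8 tert-butyl (E)-4-[5-(methoxycarbonyl)-3,6-dioxo-3,6-dihydro-2H-pyran-2-yl]-2-methylbut-2-enoate (racemic), via pyranone lactol 7 (not isolated)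
Conditions: N-bromosuccinimide, NaHCO3, THF–H2O (4:1), 0 °C; crude, then CrO3, H2SO4, H2O, acetone, 0 °C
Reagents that add atoms: water O
Why: Achmatowicz ring expansion (bromonium-triggered hydration of the furan, opening to an ene-dione and reclosure to lactol 7) followed by Jones oxidation of the lactol should give the pyrandione, the electron-poor enoate not competing for electrophilic bromine.

**Step 5**
Reactants: 8 tert-butyl (E)-4-[5-(methoxycarbonyl)-3,6-dioxo-3,6-dihydro-2H-pyran-2-yl]-2-methylbut-2-enoate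
Product: 9 methyl 6-[(E)-4-tert-butoxy-3-methyl-4-oxobut-2-en-1-yl]-5-(tert-butyldimethylsilyloxy)-2-oxo-2H-pyran-3-carboxylate
Conditions: t-BuMe2SiOTf, Et3N, CH2Cl2, −78 to 0 °C
Reagents that add atoms: tert-butyldimethylsilyl trifluoromethanesulfonate CC(C)(C)[Si](C)(C)OS(=O)(=O)C(F)(F)F
Why: Soft enolisation of the ring ketone toward the adjacent ring C–H and O-silylation should give the aromatic 5-silyloxy-2-pyrone (the 5-hydroxy-2-pyrone tautomer of 8, if already present, converges on the same product).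

**Step 6**
Reactants: 9 methyl 6-[(E)-4-tert-butoxy-3-methyl-4-oxobut-2-en-1-yl]-5-(tert-butyldimethylsilyloxy)-2-oxo-2H-pyran-3-carboxylate; 10 2,2-dimethyl-1,3-dioxole
Product: 12 tert-butyl (E)-4-[(4R,5S)-1-(tert-butyldimethylsilyloxy)-4,5-(isopropylidenedioxy)-3-(methoxycarbonyl)cyclohexa-1(6),2-dien-6-yl]-2-methylbut-2-enoate, via bridged lactone 11 (not isolated)
Conditions: Cu(OTf)2 (10 mol %), 2,2′-(propane-2,2-diyl)bis[(4S)-4-tert-butyl-4,5-dihydrooxazole] (12 mol %), 4 Å MS, 10 (3 equiv), CH2Cl2, −20 °C to rt; then toluene, 100 °C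
Reagents that add atoms: none
Why: Cu(OTf)2 bound to the bis(oxazoline) chelates the lactone carbonyl and the C3 ester of 9, lowers its LUMO and shields one face, so the electron-rich enediol ether 10 adds suprafacially across pyrone C3 and C6 in an asynchronous inverse-electron-demand [4+2] cycloaddition (bond to the electrophilic C6 leading, bond to the malonate-like C3 following), which forms the ring bonds C3–C4 and C5–C6 of the target in one operation. The closest known reaction type is the chiral Lewis-acid-catalysed inverse-demand Diels–Alder reaction of 2-pyrone-3-carboxylates with enol ethers, followed by thermal retro-[4+2] extrusion of CO2 from the bridged lactone. The six-membered carbocycle is closed by this concerted [4+2] mode (11 is a 2-oxabicyclo[2.2.2]octene), and heating then cleaves the lactone bridge as CO2 to leave the cyclohexa-1,3-diene 12, whose C3=C2 and C1=C6 double bonds are those needed for the enone and its enol ether. C4 and C5 are the only stereocentres that survive: their cis relationship follows from the cis geometry of 10 and suprafacial addition, and their absolute configuration (4R,5S) from endo addition to the pyrone face left open by the tert-butyl groups of the ligand. Dioxole 10 is symmetric (no regiochemistry), and the endo adduct gives 12 once CO2 loss flattens the two bridgehead carbons.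

**Step 7**
Reactants: 12 tert-butyl (E)-4-[(4R,5S)-1-(tert-butyldimethylsilyloxy)-4,5-(isopropylidenedioxy)-3-(methoxycarbonyl)cyclohexa-1(6),2-dien-6-yl]-2-methylbut-2-enoate
Product: 13 tert-butyl (E)-4-[(4R,5S)-1-(tert-butyldimethylsilyloxy)-3-(hydroxymethyl)-4,5-(isopropylidenedioxy)cyclohexa-1(6),2-dien-6-yl]-2-methylbut-2-enoate
Conditions: i-Bu2AlH (2.2 equiv), CH2Cl2, −78 °C; aq. KNaC4H4O6 (potassium sodium tartrate)
Reagents that add atoms: none
Why: i-Bu2AlH should reduce the methyl dienoate by 1,2-hydride delivery to the allylic alcohol at −78 °C, while the hindered tert-butyl enoate, the silyl dienol ether and the acetonide survive.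

**Step 8**
Reactants: 13 tert-butyl (E)-4-[(4R,5S)-1-(tert-butyldimethylsilyloxy)-3-(hydroxymethyl)-4,5-(isopropylidenedioxy)cyclohexa-1(6),2-dien-6-yl]-2-methylbut-2-enoate
Product: 14 tert-butyl (E)-4-[(4R,5S,6R)-3-(hydroxymethyl)-4,5-(isopropylidenedioxy)-1-oxocyclohex-2-en-6-yl]-2-methylbut-2-enoate
Conditions: Bu4NF, AcOH, THF, −40 to 0 °C
Reagents that add atoms: none
Why: Fluoride cleaves the silyl dienol ether and acetic acid protonates the cross-conjugated enolate at C6, its only nucleophilic carbon, from the face opposite the fused dioxolane, which should place the butenoate chain cis to the C5 oxygen (6R) and give the conjugated enone under kinetic control.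

**Step 9**
Reactants: 14 tert-butyl (E)-4-[(4R,5S,6R)-3-(hydroxymethyl)-4,5-(isopropylidenedioxy)-1-oxocyclohex-2-en-6-yl]-2-methylbut-2-enoate
Product: 15 tert-butyl (E)-4-[(4R,5S,6R)-3-(hydroxymethyl)-2-iodo-4,5-(isopropylidenedioxy)-1-oxocyclohex-2-en-6-yl]-2-methylbut-2-enoate
Conditions: I2, pyridine–CH2Cl2 (1:1), 0 °C to rt
Reagents that add atoms: iodine II
Why: Nucleophile-triggered α-iodination of the enone (conjugate addition of pyridine at C3, iodination of the enolate at C2, loss of pyridine) should give the 2-iodoenone, pyridine being too weak a base to enolise toward C6.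

**Step 10**
Reactants: 16 (R)-2-methyloxirane; 17 (4-bromobut-1-yn-1-yl)trimethylsilane
Product: 20 (R)-hept-6-yn-2-ol, via Grignard reagent 18 (not isolated), via silylalkynol 19 (not isolated)
Conditions: Mg, THF; CuI (10 mol %), 16, −30 to 0 °C; then MeOH, K2CO3, rt
Reagents that add atoms: none
Why: Copper-catalysed opening of the epoxide at its CH2 terminus by the homopropargyl Grignard reagent leaves the (R) carbinol carbon untouched, and methanolic K2CO3 then cleaves the alkynyl C–Si bond.

**Step 11**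
Reactants: 20 (R)-hept-6-yn-2-ol
Product: 21 (2R,6E)-7-(tributylstannyl)hept-6-en-2-ol
Conditions: Bu3SnH, PdCl2(PPh3)2 (2 mol %), THF, 0 °C to rt
Reagents that add atoms: tributyltin hydride CCCC[SnH](CCCC)CCCC
Why: Palladium-catalysed syn-hydrostannation of the terminal alkyne should place tin on the terminal carbon with E geometry, the minor internal regioisomer being removed by chromatography.

**Step 12**
Reactants: 15 tert-butyl (E)-4-[(4R,5S,6R)-3-(hydroxymethyl)-2-iodo-4,5-(isopropylidenedioxy)-1-oxocyclohex-2-en-6-yl]-2-methylbut-2-enoate; 21 (2R,6E)-7-(tributylstannyl)hept-6-en-2-ol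
Product: 22 tert-butyl (E)-4-[(4R,5S,6R)-2-[(1E,6R)-6-hydroxyhept-1-en-1-yl]-3-(hydroxymethyl)-4,5-(isopropylidenedioxy)-1-oxocyclohex-2-en-6-yl]-2-methylbut-2-enoate
Conditions: Pd2(dba)3 (5 mol %), AsPh3 (20 mol %), CuI (10 mol %), DMF, rt to 40 °C
Reagents that add atoms: none
Why: Stille coupling of the 2-iodoenone with the (E)-alkenylstannane proceeds with retention of alkene geometry under neutral conditions that should neither epimerise C6 nor eliminate the C5 oxygen.

**Step 13**
Reactants: 22 tert-butyl (E)-4-[(4R,5S,6R)-2-[(1E,6R)-6-hydroxyhept-1-en-1-yl]-3-(hydroxymethyl)-4,5-(isopropylidenedioxy)-1-oxocyclohex-2-en-6-yl]-2-methylbut-2-enoate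
Product: 23 pestallic acid I, (E)-4-[(4R,5S,6R)-4,5-dihydroxy-2-[(1E,6R)-6-hydroxyhept-1-en-1-yl]-3-(hydroxymethyl)-1-oxocyclohex-2-en-6-yl]-2-methylbut-2-enoic acid
Conditions: CF3CO2H–H2O–CH2Cl2 (9:1:10), 0 °C to rt
Reagents that add atoms: none
Why: Aqueous trifluoroacetic acid should hydrolyse the acetonide and cleave the tert-butyl ester by acidolysis (SN1 loss of the tert-butyl cation as 2-methylpropene) without touching the stereocentres.

**Compound list**
1 | 4-bromofuran-2-carbaldehyde | O=Cc1cc(Br)co1 | starting material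
2 | methyl 5-formylfuran-3-carboxylate | COC(=O)c1coc(C=O)c1 | intermediate
3 | 2-allyl-4,4,5,5-tetramethyl-1,3,2-dioxaborolane (allylboronic acid pinacol ester) | C=CCB1OC(C)(C)C(C)(C)O1 | starting material
4 | methyl 5-(1-hydroxybut-3-en-1-yl)furan-3-carboxylate (racemic) | COC(=O)c1coc(C(O)CC=C)c1 | intermediate
5 | tert-butyl methacrylate | C=C(C)C(=O)OC(C)(C)C | starting material
6 | tert-butyl (E)-5-hydroxy-5-[4-(methoxycarbonyl)furan-2-yl]-2-methylpent-2-enoate (racemic) | C/C(=C\CC(O)c1cc(C(=O)OC)co1)C(=O)OC(C)(C)C | intermediate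
7 | tert-butyl (E)-4-[6-hydroxy-5-(methoxycarbonyl)-3-oxo-3,6-dihydro-2H-pyran-2-yl]-2-methylbut-2-enoate (lactol, stereoisomer mixture) | C/C(=C\CC1OC(O)C(C(=O)OC)=CC1=O)C(=O)OC(C)(C)C | intermediate
8 | tert-butyl (E)-4-[5-(methoxycarbonyl)-3,6-dioxo-3,6-dihydro-2H-pyran-2-yl]-2-methylbut-2-enoate (racemic) | C/C(=C\CC1OC(=O)C(C(=O)OC)=CC1=O)C(=O)OC(C)(C)C | intermediate
9 | methyl 6-[(E)-4-tert-butoxy-3-methyl-4-oxobut-2-en-1-yl]-5-(tert-butyldimethylsilyloxy)-2-oxo-2H-pyran-3-carboxylate | C/C(=C\Cc1oc(=O)c(C(=O)OC)cc1O[Si](C)(C)C(C)(C)C)C(=O)OC(C)(C)C | intermediate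
10 | 2,2-dimethyl-1,3-dioxole | CC1(C)OC=CO1 | starting material
11 | endo bridged lactone (2-oxabicyclo[2.2.2]oct-5-en-3-one: bridgeheads C3 with CO2Me and C6 with the butenoate chain, C1(OTBS)=C2 alkene bridge, C4–C5 cis-acetonide bridge syn to the alkene) | C/C(=C\C[C@@]12OC(=O)[C@@](C(=O)OC)(C=C1O[Si](C)(C)C(C)(C)C)[C@@H](OC(C)(C)O3)[C@H]23)C(=O)OC(C)(C)C | intermediate
12 | tert-butyl (E)-4-[(4R,5S)-1-(tert-butyldimethylsilyloxy)-4,5-(isopropylidenedioxy)-3-(methoxycarbonyl)cyclohexa-1(6),2-dien-6-yl]-2-methylbut-2-enoate | C/C(=C\CC1=C(O[Si](C)(C)C(C)(C)C)C=C(C(=O)OC)[C@@H](OC(C)(C)O2)[C@H]12)C(=O)OC(C)(C)C | intermediate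
13 | tert-butyl (E)-4-[(4R,5S)-1-(tert-butyldimethylsilyloxy)-3-(hydroxymethyl)-4,5-(isopropylidenedioxy)cyclohexa-1(6),2-dien-6-yl]-2-methylbut-2-enoate | C/C(=C\CC1=C(O[Si](C)(C)C(C)(C)C)C=C(CO)[C@@H](OC(C)(C)O2)[C@H]12)C(=O)OC(C)(C)C | intermediate
14 | tert-butyl (E)-4-[(4R,5S,6R)-3-(hydroxymethyl)-4,5-(isopropylidenedioxy)-1-oxocyclohex-2-en-6-yl]-2-methylbut-2-enoate | C/C(=C\C[C@H]1C(=O)C=C(CO)[C@@H](OC(C)(C)O2)[C@H]12)C(=O)OC(C)(C)C | intermediate
15 | tert-butyl (E)-4-[(4R,5S,6R)-3-(hydroxymethyl)-2-iodo-4,5-(isopropylidenedioxy)-1-oxocyclohex-2-en-6-yl]-2-methylbut-2-enoate | C/C(=C\C[C@H]1C(=O)C(I)=C(CO)[C@@H](OC(C)(C)O2)[C@H]12)C(=O)OC(C)(C)C | intermediate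
16 | (R)-2-methyloxirane | C[C@@H]1CO1 | starting material
17 | (4-bromobut-1-yn-1-yl)trimethylsilane | C[Si](C)(C)C#CCCBr | starting material
18 | [4-(trimethylsilyl)but-3-yn-1-yl]magnesium bromide | C[Si](C)(C)C#CCC[Mg]Br | intermediate
19 | (R)-7-(trimethylsilyl)hept-6-yn-2-ol | C[C@@H](O)CCCC#C[Si](C)(C)C | intermediate
20 | (R)-hept-6-yn-2-ol | C[C@@H](O)CCCC#C | intermediate
21 | (2R,6E)-7-(tributylstannyl)hept-6-en-2-ol | C[C@@H](O)CCC/C=C/[Sn](CCCC)(CCCC)CCCC | intermediate
22 | tert-butyl (E)-4-[(4R,5S,6R)-2-[(1E,6R)-6-hydroxyhept-1-en-1-yl]-3-(hydroxymethyl)-4,5-(isopropylidenedioxy)-1-oxocyclohex-2-en-6-yl]-2-methylbut-2-enoate | C/C(=C\C[C@H]1C(=O)C(/C=C/CCC[C@@H](C)O)=C(CO)[C@@H](OC(C)(C)O2)[C@H]12)C(=O)OC(C)(C)C | intermediate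
23 | pestallic acid I, (E)-4-[(1R,5R,6S)-5,6-dihydroxy-3-[(1E,6R)-6-hydroxyhept-1-en-1-yl]-4-(hydroxymethyl)-2-oxocyclohex-3-en-1-yl]-2-methylbut-2-enoic acid | C/C(=C\C[C@H]1C(=O)C(/C=C/CCC[C@@H](C)O)=C(CO)[C@@H](O)[C@H]1O)C(=O)O | target

Total step count: 13 (steps 10 and 11 build stannane 21).
Longest linear sequence: 11 steps (steps 1–9, 12, 13).

**Steps most likely to fail**

Step 6. The silyloxy donor on the pyrone raises electron density at the terminus that must accept the dioxole, so the catalysed cycloaddition may be too slow to outrun decomposition of 10, or facial discrimination may erode. The fallback makes the diene electron-poorer and unveils the ketone by a different event. It sets out from 8: acylation with pivaloyl chloride and Et3N gives the enol pivalate pyrone, methyl 6-[(E)-4-tert-butoxy-3-methyl-4-oxobut-2-en-1-yl]-2-oxo-5-(pivaloyloxy)-2H-pyran-3-carboxylate F1. The same Cu(OTf)2–bis(oxazoline) cycloaddition with 10 gives the bridged lactone F2, which loses CO2 on heating to the dienyl pivalate F3. Excess i-Bu2AlH at −78 °C then reduces the methyl ester and cleaves the enol ester to an aluminium enolate (the tert-butyl ester is expected to react slowest), and an acetic acid quench protonates C6 anti to the acetonide. The route is rejoined at 14.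

Step 9. Conjugate addition of pyridine to the fully substituted C3 may be slow, and prolonged exposure to the amine could allow enolisation toward C6, with epimerisation or β-elimination of the C5 oxygen and aromatisation. The fallback places the halogen and the heptenyl chain before the carbocycle exists. It sets out from lactol 7, now isolated: iodination (I2, pyridine) at the enone α-carbon gives the iodolactol, tert-butyl (E)-4-[6-hydroxy-4-iodo-5-(methoxycarbonyl)-3-oxo-3,6-dihydro-2H-pyran-2-yl]-2-methylbut-2-enoate F4. Oxidation (CrO3, H2SO4) gives the iododione F5, and silylation as in step 5 gives the 4-iodopyrone F6. Stille coupling with 21 gives the fully substituted pyrone F7. The cycloaddition of step 6 with 10 then gives the bridged lactone F8 and, after CO2 loss, the diene ester F9. i-Bu2AlH gives the allylic alcohol F10, and buffered fluoride (Bu4NF, AcOH) sets C6 and rejoins the route at 22.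

Step 13. While the tert-butyl ester is slowly cleaved, the strong acid may dehydrate the β-hydroxy ketone (leading to aromatisation) or epimerise C6 through the enol. The fallback splits the deprotection into two mild events. It sets out from 22: aqueous acetic acid removes only the acetonide to give the tetraol tert-butyl ester, tert-butyl (E)-4-[(4R,5S,6R)-4,5-dihydroxy-2-[(1E,6R)-6-hydroxyhept-1-en-1-yl]-3-(hydroxymethyl)-1-oxocyclohex-2-en-6-yl]-2-methylbut-2-enoate F11. Its ester is then hydrolysed at pH 7 by an esterase that accepts tert-butyl esters (Bacillus subtilis esterase or Candida antarctica lipase A). The route is rejoined at 23.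

**Further compounds**
F1 | step 6 | methyl 6-[(E)-4-tert-butoxy-3-methyl-4-oxobut-2-en-1-yl]-2-oxo-5-(pivaloyloxy)-2H-pyran-3-carboxylate | C/C(=C\Cc1oc(=O)c(C(=O)OC)cc1OC(=O)C(C)(C)C)C(=O)OC(C)(C)C
F2 | step 6 | endo bridged lactone from F1 and 10 (C1 pivalate analogue of 11) | C/C(=C\C[C@@]12OC(=O)[C@@](C(=O)OC)(C=C1OC(=O)C(C)(C)C)[C@@H](OC(C)(C)O3)[C@H]23)C(=O)OC(C)(C)C
F3 | step 6 | tert-butyl (E)-4-[(4R,5S)-4,5-(isopropylidenedioxy)-3-(methoxycarbonyl)-1-(pivaloyloxy)cyclohexa-1(6),2-dien-6-yl]-2-methylbut-2-enoate | C/C(=C\CC1=C(OC(=O)C(C)(C)C)C=C(C(=O)OC)[C@@H](OC(C)(C)O2)[C@H]12)C(=O)OC(C)(C)C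
F4 | step 9 | tert-butyl (E)-4-[6-hydroxy-4-iodo-5-(methoxycarbonyl)-3-oxo-3,6-dihydro-2H-pyran-2-yl]-2-methylbut-2-enoate | C/C(=C\CC1OC(O)C(C(=O)OC)=C(I)C1=O)C(=O)OC(C)(C)C
F5 | step 9 | tert-butyl (E)-4-[4-iodo-5-(methoxycarbonyl)-3,6-dioxo-3,6-dihydro-2H-pyran-2-yl]-2-methylbut-2-enoate | C/C(=C\CC1OC(=O)C(C(=O)OC)=C(I)C1=O)C(=O)OC(C)(C)C
F6 | step 9 | methyl 6-[(E)-4-tert-butoxy-3-methyl-4-oxobut-2-en-1-yl]-5-(tert-butyldimethylsilyloxy)-4-iodo-2-oxo-2H-pyran-3-carboxylate | C/C(=C\Cc1oc(=O)c(C(=O)OC)c(I)c1O[Si](C)(C)C(C)(C)C)C(=O)OC(C)(C)C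
F7 | step 9 | methyl 6-[(E)-4-tert-butoxy-3-methyl-4-oxobut-2-en-1-yl]-5-(tert-butyldimethylsilyloxy)-4-[(1E,6R)-6-hydroxyhept-1-en-1-yl]-2-oxo-2H-pyran-3-carboxylate | C/C(=C\Cc1oc(=O)c(C(=O)OC)c(/C=C/CCC[C@@H](C)O)c1O[Si](C)(C)C(C)(C)C)C(=O)OC(C)(C)C
F8 | step 9 | endo bridged lactone from F7 and 10 (C2-heptenyl analogue of 11) | C/C(=C\C[C@@]12OC(=O)[C@@](C(=O)OC)(C(/C=C/CCC[C@@H](C)O)=C1O[Si](C)(C)C(C)(C)C)[C@@H](OC(C)(C)O3)[C@H]23)C(=O)OC(C)(C)C
F9 | step 9 | tert-butyl (E)-4-[(4R,5S)-1-(tert-butyldimethylsilyloxy)-2-[(1E,6R)-6-hydroxyhept-1-en-1-yl]-4,5-(isopropylidenedioxy)-3-(methoxycarbonyl)cyclohexa-1(6),2-dien-6-yl]-2-methylbut-2-enoate | C/C(=C\CC1=C(O[Si](C)(C)C(C)(C)C)C(/C=C/CCC[C@@H](C)O)=C(C(=O)OC)[C@@H](OC(C)(C)O2)[C@H]12)C(=O)OC(C)(C)C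
F10 | step 9 | tert-butyl (E)-4-[(4R,5S)-1-(tert-butyldimethylsilyloxy)-2-[(1E,6R)-6-hydroxyhept-1-en-1-yl]-3-(hydroxymethyl)-4,5-(isopropylidenedioxy)cyclohexa-1(6),2-dien-6-yl]-2-methylbut-2-enoate | C/C(=C\CC1=C(O[Si](C)(C)C(C)(C)C)C(/C=C/CCC[C@@H](C)O)=C(CO)[C@@H](OC(C)(C)O2)[C@H]12)C(=O)OC(C)(C)C
F11 | step 13 | tert-butyl (E)-4-[(4R,5S,6R)-4,5-dihydroxy-2-[(1E,6R)-6-hydroxyhept-1-en-1-yl]-3-(hydroxymethyl)-1-oxocyclohex-2-en-6-yl]-2-methylbut-2-enoate | C/C(=C\C[C@H]1C(=O)C(/C=C/CCC[C@@H](C)O)=C(CO)[C@@H](O)[C@H]1O)C(=O)OC(C)(C)C
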